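Numbering: N4; C5–C8 are the four CH2 groups from N4 to the ketone C9; C10 bears ethyl. Ring D is the lactone O–C11–C12–C13(CH3)–C14(=O). Ring A is the lactam N4–C9a(=O)–C1(OH)–C2–C3. Ring E is the lactone O–C18–C19–C20(CH3)–C21(=O) on C3.
Cuts, in retrosynthetic order: C7=C8 unsaturation and the C1 O-benzyl group; C5–C6, which opens the eleven-membered ring N4-C5-C6-C7-C8-C9-C10-C11-C12-C1-C9a (the eight-atom bridge of the 1-azabicyclo[8.2.1]tridecane core); C10–C11 (aldol) with the C11–O–C14 lactone bond; C1–C12 (Michael) with C13–CH3; C18–C19 (ketone synthesis).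
Enabling feature: N4–C5–C6–C7–C8–C9(=O) is a δ-amido ketone. C5 is a methylene on the lactam nitrogen (latent N-acyliminium carbon) and C6 is the γ-carbon of the C9 ketone, so the two ends are polarity-matched for an intramolecular vinylogous Mannich closure.
Forward order: ring A (chiral pool), then the C18–C21 chain, the C1–C12 union with a masked ring D, ring E, ring D by aldol and lactonisation, and last the eleven-membered ring.
Stereochemistry: C3 comes from L-pyroglutamic acid and C20 from (R)-3-bromo-2-methylpropanol. C18 is set by Felkin–Anh reduction. C1 is set by enolate attack anti to the C3 chain, C12 and C13 by attack anti to the menthyloxy group and then anti to C12. C10 and C11 are set by a (Z)-boron enolate syn-aldol on the anti-Felkin aldehyde face.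
Helpers: the N-CH2OMe group protects N4 from step 2 and becomes C5. The propenyl ketone supplies C6–C8 and its double bond leaves with the benzyl ether in the last step.

Key step: step 14

Assumption: the target is treated as the open C1-hydroxy C9-ketone as drawn (not a transannular hemiketal), and compound 13 is taken as a catalogue compound.

Step 1
Reactants: 1 L-pyroglutamic acid
Product: 2 (S)-N-methoxy-N-methyl-5-oxopyrrolidine-2-carboxamide
Conditions: 1,1'-carbonyldiimidazole, CH2Cl2, 0 °C to rt; then MeNH(OMe)·HCl, rt
Reagents that add atoms: N,O-dimethylhydroxylamine hydrochloride, CNOC.Cl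
Why: Amide coupling through the acyl imidazolide gives the N-methoxy-N-methylamide needed for a clean ketone synthesis, and the chiral-pool stereocentre C3 (S) is carried over unchanged.

Step 2
Reactants: 2 (S)-N-methoxy-N-methyl-5-oxopyrrolidine-2-carboxamide; 3 chloromethyl methyl ether
Product: 4 (S)-N-methoxy-1-(methoxymethyl)-N-methyl-5-oxopyrrolidine-2-carboxamide
Conditions: LiN(SiMe3)2 (1.0 equiv), THF, −78 °C; then 3, −78 to 0 °C
Reagents that add atoms: none
Why: N-Alkylation of the lithium lactamate (N–H is the most acidic site, so C3 is not deprotonated) installs an N,O-aminal that protects N4 through the enolate chemistry and already contains C5 as a latent N-acyliminium carbon.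

Step 3
Reactants: 5 (R)-3-bromo-2-methylpropan-1-ol
Product: 6 (R)-(3-bromo-2-methylpropoxy)(tert-butyl)dimethylsilane
Conditions: t-BuMe2SiCl, imidazole, DMF, rt
Reagents that add atoms: tert-butyldimethylsilyl chloride, CC(C)(C)[Si](C)(C)Cl
Why: Standard silyl ether formation masks the primary alcohol (future C21) and leaves the chiral-pool stereocentre C20 untouched.

Step 4
Reactants: 6 (R)-(3-bromo-2-methylpropoxy)(tert-butyl)dimethylsilane; 4 (S)-N-methoxy-1-(methoxymethyl)-N-methyl-5-oxopyrrolidine-2-carboxamide
Product: 8 (S)-5-[(S)-4-(tert-butyldimethylsilyloxy)-3-methylbutanoyl]-1-(methoxymethyl)pyrrolidin-2-one, via organomagnesium bromide 7 (not isolated)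
Conditions: 6, Mg turnings, THF, 40 °C; then 4, THF, −20 to 0 °C; cold 1 M aq HCl
Reagents that add atoms: none
Why: Grignard formation and acyl substitution on the N-methoxy-N-methylamide should stop at the ketone because the chelated tetrahedral adduct survives until the quench and the N-alkyl lactam carbonyl is far less electrophilic, so the C18–C19 bond is made without touching C3 or C20.

Step 5
Reactants: 8 (S)-5-[(S)-4-(tert-butyldimethylsilyloxy)-3-methylbutanoyl]-1-(methoxymethyl)pyrrolidin-2-one
Product: 9 (S)-5-[(1S,3S)-4-(tert-butyldimethylsilyloxy)-1-hydroxy-3-methylbutyl]-1-(methoxymethyl)pyrrolidin-2-one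
Conditions: LiBH(s-Bu)3, THF, −78 °C; H2O
Reagents that add atoms: none
Why: Felkin–Anh-controlled ketone reduction by a bulky, non-chelating borohydride (hydride antiperiplanar to the C3–N4 bond) should set C18 as S, which is the syn (threo) N4/O relationship of the target.

Step 6
Reactants: 9 (S)-5-[(1S,3S)-4-(tert-butyldimethylsilyloxy)-1-hydroxy-3-methylbutyl]-1-(methoxymethyl)pyrrolidin-2-one
Product: 10 (S)-5-[(1S,3S)-1,4-bis(tert-butyldimethylsilyloxy)-3-methylbutyl]-1-(methoxymethyl)pyrrolidin-2-one
Conditions: t-BuMe2SiCl, imidazole, DMAP (cat.), DMF, 40 °C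
Reagents that add atoms: tert-butyldimethylsilyl chloride, CC(C)(C)[Si](C)(C)Cl
Why: Silyl ether formation with the chloride (not the triflate, which could ionise the N,O-aminal) masks ring E as a base-stable 1,4-diol without an acidic C20–H and enlarges the C3 substituent that will steer the C1 enolate.

Step 7
Reactants: 10 (S)-5-[(1S,3S)-1,4-bis(tert-butyldimethylsilyloxy)-3-methylbutyl]-1-(methoxymethyl)pyrrolidin-2-one
Product: 11 (3R,5S)-3-hydroxy derivative of 10 (C1–OH trans to the C3 side chain)
Conditions: LiN(i-Pr)2, THF, −78 °C; 2-(phenylsulfonyl)-3-phenyloxaziridine, −78 °C; AcOH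
Reagents that add atoms: 2-(phenylsulfonyl)-3-phenyloxaziridine, O=S(=O)(c1ccccc1)N1OC1c1ccccc1
Why: Electrophilic α-hydroxylation of the lactam enolate with an N-sulfonyloxaziridine brings in the C1 oxygen, expected anti to the C3 chain, although this configuration does not matter because C1 is planarised again in step 9.

Step 8
Reactants: 11 (3R,5S)-3-hydroxy lactam
Product: 12 (3R,5S)-3-benzyloxy-5-[(1S,3S)-1,4-bis(tert-butyldimethylsilyloxy)-3-methylbutyl]-1-(methoxymethyl)pyrrolidin-2-one
Conditions: NaH, BnBr, n-Bu4NI (cat.), THF–DMF, 0 °C to rt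
Reagents that add atoms: benzyl bromide, BrCc1ccccc1
Why: Williamson etherification gives an α-alkoxy lactam whose oxygen is blocked against retro-aldol and elimination pathways until the neutral hydrogenolysis of the last step.

Step 9
Reactants: 12 (3R,5S)-3-benzyloxy lactam; 13 (5S)-5-[(1S,2R,5S)-menthyloxy]furan-2(5H)-one
Product: 15 Michael–methylation adduct (1R,3S,11S,12R,13S,18S,20S): C1 carries OBn (cis to the C3 chain) and the 11-menthyloxy-13-methyl-14-oxotetrahydrofuran-12-yl group (trans to the C3 chain), via lithium lactone enolate 14 (not isolated)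
Conditions: LiN(i-Pr)2, THF, −78 °C; 13, −78 °C; then MeI, DMPU, −78 to −30 °C
Reagents that add atoms: iodomethane, CI
Why: In this tandem Michael addition–enolate alkylation the planar C1 enolate should react on the face anti to the bulky C3 chain (sets C1), the butenolide on the face anti to its menthyloxy group (sets C12), and the resulting lactone enolate 14 should be methylated anti to the new C12 substituent (sets C13).

Step 10
Reactants: 15 Michael–methylation adduct
Product: 16 diol ester acetal (1R,3S,12R,13S,18S,20S): C12 carries CH(OMe)2 (C11) and CH(CH3)CO2Me (C13 and C14) and the side chain is the free C18/C21 diol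
Conditions: HCl (0.5 M in MeOH), HC(OMe)3, 40 °C
Reagents that add atoms: methanol, CO
Why: Acid-catalysed transesterification and transacetalisation opens the acyloxy acetal to methyl ester plus dimethyl acetal (driven by the orthoformate, which removes the water), and the same medium solvolyses both silyl ethers, while the N-CH2OMe group can only exchange degenerately with the solvent and no stereocentre is touched.

Step 11
Reactants: 16 diol ester acetal
Product: 17 ring E lactone (1R,3S,12R,13S,18S,20S) with C11 dimethyl acetal and C14 methyl ester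
Conditions: TEMPO (cat.), PhI(OAc)2, CH2Cl2, rt
Reagents that add atoms: none
Why: Oxoammonium-mediated oxidative lactonisation of a 1,4-diol oxidises the primary C21 alcohol first, and the derived lactol with the C18 hydroxyl is oxidised on to ring E without base, so C18 and C20 keep the cis relationship built in steps 3 to 5.

Step 12
Reactants: 17 ring E lactone acetal
Product: 18 C11 aldehyde (1R,3S,12R,13S,18S,20S) with C14 methyl ester
Conditions: CF3CO2H–H2O (9:1), CH2Cl2, 0 °C
Reagents that add atoms: water, O
Why: Mild acetal hydrolysis frees the aldehyde under acidic conditions that should neither epimerise C12 nor expel the β-benzyloxy group, and that are too mild to cleave the N-acyl N,O-aminal.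

Step 13
Reactants: 18 C11 aldehyde; 19 (E)-hept-2-en-4-one
Product: 22 seco propenyl ketone (1R,3S,10S,11R,12S,13S,18S,20S) with rings A, D and E closed and N4–CH2OMe intact, via boron enolate 20 (not isolated), via aldol adduct 21 (not isolated)
Conditions: 19, n-Bu2BOTf, i-Pr2NEt, CH2Cl2, −78 to 0 °C; 18, −78 to −20 °C; pH 7 buffer, MeOH, H2O2, 0 °C; then camphorsulfonic acid (cat.), CH2Cl2, rt
Reagents that add atoms: none
Why: In this boron-mediated syn-aldol through a Zimmerman–Traxler chair the (Z)-enolate formed at the only α-CH2 (C10) should give the 10,11-syn pair, should attack the anti-Felkin aldehyde face that (Z)-enolates prefer (no syn-pentane contact between the C10 ethyl group and C13) to give the 11,12-anti relation, and the C11 hydroxyl then closes cis-substituted ring D by 5-exo-trig lactonisation with loss of methanol.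

Step 14
Reactants: 22 seco propenyl ketone
Product: 24 macrocyclic (E)-enone benzyl ether (7,8-didehydro-1-O-benzyl target), via silyloxydiene N-acyliminium triflate 23 (not isolated)
Conditions: 22 added slowly (syringe pump) to Me3SiOTf (4 equiv), i-Pr2NEt (2 equiv), CH2Cl2 (final 1 mM), −40 to −10 °C; aq NaHCO3
Reagents that add atoms: none
Why: Proposed new method: Me3SiOTf silylates the C9 enone oxygen and i-Pr2NEt removes a C6–H to give the 2-silyloxydiene, further Me3SiOTf ionises the N4–CH2–OMe aminal, and in the resulting ion 23 the diene terminus C6 attacks the iminium carbon C5, after which loss of the silyl group from the C9 oxocarbenium ion returns the conjugated enone and Me3SiOTf. The closest known reaction types are the vinylogous Mukaiyama–Mannich (γ-amidoalkylation) reaction of silyl dienol ethers with N-acyliminium ions and the one-pot silyl triflate/amine Mannich addition of ketones to N,O-acetals, which are established intermolecularly and for common ring sizes but not for an eleven-membered ring. The one ring closed is the eleven-membered ring, that is the eight-atom bridge of the 1-azabicyclo[8.2.1]tridecane, in an 11-endo-trig mode at the iminium carbon with the enol unit endocyclic. No stereocentre is formed, and the C7=C8 geometry (E expected from the extended diene) or any double-bond shift is erased in step 15. The step needs enolisation at C6 and not at C10, which the substrate secures because C10–H is tertiary, flanked by ethyl and ring D, and would lead to a tetrasubstituted enol ether with allylic strain, and it needs γ- over α-attack, which is secured because C6 is the unhindered terminus while attack through C8 would give a more strained nine-membered ring and an unconjugated product. Ring closure over oligomerisation is secured by slow addition at high dilution and by the cis C11/C12 substitution of ring D at the quaternary C1, which turns both chain ends to the same face of ring A.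

Step 15
Reactants: 24 macrocyclic enone benzyl ether
Product: 25 target CNP0221273.1 (1R,3S,10S,11R,12S,13S,18S,20S)
Conditions: H2 (1 atm), Pd(OH)2/C, EtOAc–EtOH, rt
Reagents that add atoms: none
Why: Heterogeneous catalytic hydrogenation saturates the C7=C8 double bond and hydrogenolyses the tertiary benzyl ether in one neutral operation that should spare the ketone, both lactones and the base-sensitive β-acyloxy ketone, and no stereocentre is formed or exposed.

Compound list
1 | L-pyroglutamic acid | N1C(=O)CC[C@H]1C(=O)O | starting material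
2 | (S)-N-methoxy-N-methyl-5-oxopyrrolidine-2-carboxamide | N1C(=O)CC[C@H]1C(=O)N(C)OC | intermediate
3 | chloromethyl methyl ether | COCCl | starting material
4 | (S)-N-methoxy-1-(methoxymethyl)-N-methyl-5-oxopyrrolidine-2-carboxamide | COCN1C(=O)CC[C@H]1C(=O)N(C)OC | intermediate
5 | (R)-3-bromo-2-methylpropan-1-ol | BrC[C@H](C)CO | starting material
6 | (R)-(3-bromo-2-methylpropoxy)(tert-butyl)dimethylsilane | BrC[C@H](C)CO[Si](C)(C)C(C)(C)C | intermediate
7 | (R)-[3-(tert-butyldimethylsilyloxy)-2-methylpropyl]magnesium bromide | Br[Mg]C[C@H](C)CO[Si](C)(C)C(C)(C)C | intermediate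
8 | C18 ketone (3S,20S) | COCN1C(=O)CC[C@H]1C(=O)C[C@H](C)CO[Si](C)(C)C(C)(C)C | intermediate
9 | C18 alcohol (3S,18S,20S) | COCN1C(=O)CC[C@H]1[C@@H](O)C[C@H](C)CO[Si](C)(C)C(C)(C)C | intermediate
10 | bis-silyl ether (3S,18S,20S) | COCN1C(=O)CC[C@H]1[C@@H](O[Si](C)(C)C(C)(C)C)C[C@H](C)CO[Si](C)(C)C(C)(C)C | intermediate
11 | C1 alcohol (1R,3S,18S,20S) | COCN1C(=O)[C@H](O)C[C@H]1[C@@H](O[Si](C)(C)C(C)(C)C)C[C@H](C)CO[Si](C)(C)C(C)(C)C | intermediate
12 | C1 benzyl ether (1R,3S,18S,20S) | COCN1C(=O)[C@H](OCc2ccccc2)C[C@H]1[C@@H](O[Si](C)(C)C(C)(C)C)C[C@H](C)CO[Si](C)(C)C(C)(C)C | intermediate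
13 | (5S)-5-[(1S,2R,5S)-menthyloxy]furan-2(5H)-one | O=C1C=C[C@@H](O[C@H]2C[C@@H](C)CC[C@@H]2C(C)C)O1 | starting material
14 | lithium lactone enolate after Michael addition | COCN1C(=O)[C@@](OCc2ccccc2)(C[C@H]1[C@@H](O[Si](C)(C)C(C)(C)C)C[C@H](C)CO[Si](C)(C)C(C)(C)C)[C@@H]1[C@@H](O[C@H]2C[C@@H](C)CC[C@@H]2C(C)C)OC([O-])=C1.[Li+] | intermediate
15 | Michael–methylation adduct | COCN1C(=O)[C@@](OCc2ccccc2)(C[C@H]1[C@@H](O[Si](C)(C)C(C)(C)C)C[C@H](C)CO[Si](C)(C)C(C)(C)C)[C@@H]1[C@@H](O[C@H]2C[C@@H](C)CC[C@@H]2C(C)C)OC(=O)[C@H]1C | intermediate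
16 | diol, methyl ester, dimethyl acetal | COCN1C(=O)[C@@](OCc2ccccc2)(C[C@H]1[C@@H](O)C[C@H](C)CO)[C@H](C(OC)OC)[C@H](C)C(=O)OC | intermediate
17 | ring E lactone, methyl ester, dimethyl acetal | COCN1C(=O)[C@@](OCc2ccccc2)(C[C@H]1[C@@H]1C[C@H](C)C(=O)O1)[C@H](C(OC)OC)[C@H](C)C(=O)OC | intermediate
18 | C11 aldehyde | COCN1C(=O)[C@@](OCc2ccccc2)(C[C@H]1[C@@H]1C[C@H](C)C(=O)O1)[C@H](C=O)[C@H](C)C(=O)OC | intermediate
19 | (E)-hept-2-en-4-one | C/C=C/C(=O)CCC | starting material
20 | (Z)-dibutylboron enolate of 19 | CC/C=C(\OB(CCCC)CCCC)/C=C/C | intermediate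
21 | syn-aldol adduct | COCN1C(=O)[C@@](OCc2ccccc2)(C[C@H]1[C@@H]1C[C@H](C)C(=O)O1)[C@H]([C@@H](O)[C@H](CC)C(=O)/C=C/C)[C@H](C)C(=O)OC | intermediate
22 | seco propenyl ketone with rings A, D, E | COCN1C(=O)[C@@](OCc2ccccc2)(C[C@H]1[C@@H]1C[C@H](C)C(=O)O1)[C@@H]1[C@H]([C@H](CC)C(=O)/C=C/C)OC(=O)[C@H]1C | intermediate
23 | silyloxydiene N-acyliminium triflate | C=[N+]1C(=O)[C@@](OCc2ccccc2)(C[C@H]1[C@@H]1C[C@H](C)C(=O)O1)[C@@H]1[C@H]([C@H](CC)/C(O[Si](C)(C)C)=C/C=C)OC(=O)[C@H]1C.[O-]S(=O)(=O)C(F)(F)F | intermediate
24 | macrocyclic (E)-enone benzyl ether | CC[C@@H]1C(=O)/C=C/CCN2C(=O)[C@@](OCc3ccccc3)(C[C@H]2[C@@H]2C[C@H](C)C(=O)O2)[C@@H]2[C@H]1OC(=O)[C@H]2C | intermediate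
25 | CNP0221273.1 | CC[C@@H]1C(=O)CCCCN2C(=O)[C@@](O)(C[C@H]2[C@@H]2C[C@H](C)C(=O)O2)[C@@H]2[C@H]1OC(=O)[C@H]2C | target

Total steps: 15. Longest linear sequence: 14 (steps 1, 2 and 4 to 15, from 1).

Steps most likely to fail

Step 14: oligomerisation, or enolisation toward C10 followed by β-elimination of the ring D carboxylate, may outrun the eleven-membered closure. The fallback sets out from 22 and comes back at 24, and it uses known chemistry. The aminal of 22 is ionised in the presence of allyltrimethylsilane (Me3SiOTf cat., CH2Cl2, −78 °C; Hosomi–Sakurai-type amidoalkylation). This makes C5–C6 intermolecularly and should give the N-(but-3-enyl) lactam F1. Ring-closing metathesis of its terminal alkene with the propenyl ketone (second-generation Hoveyda–Grubbs catalyst, toluene, 1 mM, 80 °C) then closes the ring at C7=C8 and delivers 24.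

Step 9: proton transfer to the butenolide, retro-Michael reaction or eroded facial selectivity may defeat bond formation at the fully substituted enolate carbon. The fallback sets out from 12 and comes back at 15, and replaces the anionic tandem process by a neutral silyl-transfer sequence. LiN(i-Pr)2 and Me3SiCl convert 12 into the cyclic silyl ketene N,O-acetal F2. A Lewis-base-catalysed Mukaiyama–Michael addition to 13 (n-Bu4N(O2CPh) cat., THF, −78 to 0 °C, mild acidic work-up) should give the unmethylated adduct F3 under the same two facial controls. A separate enolate methylation at C13, the only acidic site left (LiN(i-Pr)2, MeI, THF, −78 °C), gives 15.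

Step 13: poor aldehyde-face selectivity, or enolisation and loss of the β-benzyloxy group of the hindered aldehyde, may erode C10/C11. The fallback sets out from 18 and comes back at 22, and moves the control to an auxiliary. An Evans syn-aldol reaction of (S)-4-benzyl-3-butanoyloxazolidin-2-one (n-Bu2BOTf, Et3N, CH2Cl2, −78 to 0 °C), followed by acid lactonisation, should give the ring D imide F4. LiSEt (THF, 0 °C) exchanges the auxiliary for the ethyl thioester F5. A Liebeskind–Srogl coupling with (E)-prop-1-enylboronic acid (Pd2(dba)3, tri(2-furyl)phosphine, copper thiophene-2-carboxylate CuO2CC4H3S, THF, 50 °C) gives 22 under neutral conditions.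

Further compounds
F1 | step 14 | N-(but-3-enyl) lactam propenyl ketone | C=CCCN1C(=O)[C@@](OCc2ccccc2)(C[C@H]1[C@@H]1C[C@H](C)C(=O)O1)[C@@H]1[C@H]([C@H](CC)C(=O)/C=C/C)OC(=O)[C@H]1C
F2 | step 9 | cyclic trimethylsilyl ketene N,O-acetal of 12 | COCN1C(O[Si](C)(C)C)=C(OCc2ccccc2)C[C@H]1[C@@H](O[Si](C)(C)C(C)(C)C)C[C@H](C)CO[Si](C)(C)C(C)(C)C
F3 | step 9 | unmethylated Michael adduct | COCN1C(=O)[C@@](OCc2ccccc2)(C[C@H]1[C@@H](O[Si](C)(C)C(C)(C)C)C[C@H](C)CO[Si](C)(C)C(C)(C)C)[C@@H]1[C@@H](O[C@H]2C[C@@H](C)CC[C@@H]2C(C)C)OC(=O)C1
F4 | step 13 | ring D lactone N-acyloxazolidinone | COCN1C(=O)[C@@](OCc2ccccc2)(C[C@H]1[C@@H]1C[C@H](C)C(=O)O1)[C@@H]1[C@H]([C@H](CC)C(=O)N2[C@@H](Cc3ccccc3)COC2=O)OC(=O)[C@H]1C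
F5 | step 13 | ring D lactone S-ethyl thioester | COCN1C(=O)[C@@](OCc2ccccc2)(C[C@H]1[C@@H]1C[C@H](C)C(=O)O1)[C@@H]1[C@H]([C@H](CC)C(=O)SCC)OC(=O)[C@H]1C
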